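Locants follow the target: C1 is the epoxide carbon carrying C7 (CH2OBz), C2 bears OAc, C3 bears OBz, C4=C5 is the alkene and C6 is the epoxide CH. The quaternary C1 with its C7 carbon, the adjacent C6 and the C4=C5 double bond of the cyclohexene ring are read as a γ,δ-unsaturated acid, the product of an ester-enolate Claisen shift. One Ireland–Claisen ring contraction of an L-gulono-1,5-lactone therefore makes C1–C6, closes the carbocycle and sets C1 and C6. Its precursor is the tris-TBS δ-lactone carrying an (E)-2-(4-methoxybenzyloxy)vinyl group at the carbinol carbon. O6 later leaves as a mesylate when O1 closes the epoxide.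

Key step: step 10

Remark: gulonate locants are used up to the rearrangement precursor; from step 10 on the target locants apply (lactone carbonyl carbon = C7, gulonate C2 to C6 = C1 to C5, ylide carbon = C6). TBS = tert-butyldimethylsilyl.
Assumption: the E and Z enol ethers formed in step 9 can be separated on amine-treated silica; only the E isomer is carried forward.

Step 1
Reactants: 1 4-methoxybenzyl alcohol; 2 chloromethyl methyl sulfide
Product: 3 4-methoxybenzyl methylthiomethyl ether
Conditions: NaH, NaI (cat.), DME, 0 °C → rt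
Reagents that add atoms: none
Why: Williamson etherification of the sodium alkoxide with the α-chloro sulfide (methylthiomethyl ether formation) is a reliable SN2 process for a primary benzylic alcohol.

Step 2
Reactants: 3 4-methoxybenzyl methylthiomethyl ether
Product: 5 (4-methoxybenzyloxymethyl)triphenylphosphonium chloride, via 4-methoxybenzyl chloromethyl ether 4 (not isolated)
Conditions: SO2Cl2, CH2Cl2, −78 °C; volatiles removed; PPh3, toluene, rt
Reagents that add atoms: sulfuryl chloride O=S(=O)(Cl)Cl; triphenylphosphine c1ccc(cc1)P(c1ccccc1)c1ccccc1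
Why: Chlorinolysis of the O,S-acetal gives the α-chloro ether, which alkylates triphenylphosphine (SN2 quaternisation) to the Wittig salt.

Step 3
Reactants: 6 L-gulono-1,4-lactone
Product: 7 5,6-O-isopropylidene-L-gulono-1,4-lactone
Conditions: 2-methoxypropene, TsOH·H2O (cat.), DMF, 0 °C
Reagents that add atoms: 2-methoxypropene COC(C)=C
Why: Kinetic acid-catalysed acetalisation with the enol ether should engage the terminal 5,6-diol as a dioxolane in preference to the ring diol and touches no stereocentre.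

Step 4
Reactants: 7 5,6-O-isopropylidene-L-gulono-1,4-lactone
Product: 8 2,3-bis-O-TBS-5,6-O-isopropylidene-L-gulono-1,4-lactone
Conditions: TBSCl, imidazole, DMAP (cat.), DMF, rt → 40 °C
Reagents that add atoms: tert-butyldimethylsilyl chloride CC(C)(C)[Si](C)(C)Cl
Why: Imidazole-promoted silylation caps both secondary hydroxyls as base-stable silyl ethers, which are poor leaving groups in the later enolate chemistry.

Step 5
Reactants: 8 2,3-bis-O-TBS-5,6-O-isopropylidene-L-gulono-1,4-lactone
Product: 9 2,3-bis-O-TBS-5,6-O-isopropylidene-L-gulonic acid N-methoxy-N-methylamide (4-OH free)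
Conditions: MeNH(OMe)·HCl, AlMe3, CH2Cl2, 0 °C → rt; crude used directly
Reagents that add atoms: N,O-dimethylhydroxylamine hydrochloride CNOC.Cl
Why: Weinreb aminolysis of the lactone by the aluminium amide opens the five-membered ring under weakly basic conditions and exposes O4, the one oxygen the γ-lactone had masked.

Step 6
Reactants: 9 2,3-bis-O-TBS-5,6-O-isopropylidene-L-gulonic acid N-methoxy-N-methylamide
Product: 10 2,3,4-tris-O-TBS-5,6-O-isopropylidene-L-gulonic acid N-methoxy-N-methylamide
Conditions: TBSOTf, 2,6-lutidine, CH2Cl2, −78 → 0 °C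
Reagents that add atoms: tert-butyldimethylsilyl triflate CC(C)(C)[Si](C)(C)OS(=O)(=O)C(F)(F)F
Why: Silyl triflate silylation of the hindered secondary alcohol is fast at low temperature and blocks return to the γ-lactone, so that only O5 can later lactonise.

Step 7
Reactants: 10 2,3,4-tris-O-TBS-5,6-O-isopropylidene-L-gulonic acid N-methoxy-N-methylamide
Product: 12 2,3,4-tris-O-TBS-L-gulono-1,5-lactone (6-OH free), via dihydroxy Weinreb amide 11 (not isolated)
Conditions: AcOH/H2O/THF (3:1:1), 45 °C
Reagents that add atoms: none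
Why: Mild aqueous acid hydrolyses the terminal acetonide while the hindered secondary silyl ethers should persist, and the freed 5-hydroxyl displaces the N-methoxy-N-methylamide (acid-promoted lactonisation) to the six-membered lactone in preference to the seven-membered one through O6.

Step 8
Reactants: 12 2,3,4-tris-O-TBS-L-gulono-1,5-lactone
Product: 13 2,3,4-tris-O-TBS-L-gulono-1,5-lactone 6-aldehyde (C6 oxidised to CHO)
Conditions: Dess–Martin periodinane, CH2Cl2, 0 °C → rt; used crude
Reagents that add atoms: none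
Why: Dess–Martin oxidation converts the primary alcohol to the aldehyde without base, which protects the epimerisable α-acyloxy centre and the β-silyloxy group.

Step 9
Reactants: 13 2,3,4-tris-O-TBS-L-gulono-1,5-lactone 6-aldehyde; 5 (4-methoxybenzyloxymethyl)triphenylphosphonium chloride
Product: 15 (3S,4S,5R,6S)-3,4,5-tris(TBSO)-6-[(E)-2-(4-methoxybenzyloxy)ethenyl]oxan-2-one (L-gulo δ-lactone), via alkoxymethylidene ylide 14 (not isolated)
Conditions: 5, NaN(SiMe3)2, THF, 0 °C; then 13, −78 → 0 °C; E isomer isolated on Et3N-treated silica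
Reagents that add atoms: none
Why: Wittig olefination by the alkoxymethylidene ylide is much faster at the aldehyde than at the lactone at low temperature and is expected to give both enol ether geometries, from which the E isomer needed for the next step is separated.

Step 10
Reactants: 15 (3S,4S,5R,6S)-3,4,5-tris(TBSO)-6-[(E)-2-(4-methoxybenzyloxy)ethenyl]oxan-2-one
Product: 18 (1S,2S,3R,6R)-1,2,3-tris(TBSO)-6-(4-methoxybenzyloxy)cyclohex-4-ene-1-carboxylic acid, via silyl ketene acetal 16 (not isolated), via trimethylsilyl ester 17 (not isolated)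
Conditions: KN(SiMe3)2, Me3SiCl, Et3N, THF–toluene, −78 °C → rt; then 90 °C; aq. citric acid
Reagents that add atoms: none
Why: Deprotonation in the presence of Me3SiCl traps the lactone enolate as the endocyclic silyl ketene acetal 16, which on heating undergoes a concerted suprafacial [3,3]-sigmatropic shift over C1=C7–O–C4–C5=C6 that makes C1–C6, breaks C4–O and moves the double bond to C4=C5; the closest known reaction type is the Ireland–Claisen ring contraction of 6-alkenyl δ-lactones to cyclohexenecarboxylic acids. The cyclohexene ring is closed by this pericyclic C1–C6 bond formation through a boat-shaped six-atom array, the only one the six-membered lactone tether allows. C1 is controlled by the C4 carbinol centre carried over from gulonate C5, since the carboxyl carbon C7 is delivered to the ring face that the lactone oxygen leaves, while enolisation has erased the former gulonate C2 centre so that its configuration is irrelevant. C6 is controlled by the E geometry of the enol ether, which in the boat array places the C6 oxygen cis to C7 and trans to the C1 oxygen, the relationship needed for the later epoxide closure. The selectivity required is therefore only O-silylation over E1cB loss of the C2 silyloxy group, secured by the internal Me3SiCl quench at −78 °C and by the poor leaving-group ability of a silyloxide; facial and topological selectivity are enforced by the ring.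

Step 11
Reactants: 18 (1S,2S,3R,6R)-1,2,3-tris(TBSO)-6-(4-methoxybenzyloxy)cyclohex-4-ene-1-carboxylic acid
Product: 19 (1S,2S,3R,6R)-[1,2,3-tris(TBSO)-6-(4-methoxybenzyloxy)cyclohex-4-en-1-yl]methanol
Conditions: LiAlH4, THF, 0 → 50 °C
Reagents that add atoms: none
Why: Hydride reduction of the carboxylic acid gives the neopentyl primary alcohol while ethers and the isolated alkene are inert, and a silyl shift towards the new alkoxide would be harmless because every silyl group is removed in the next step.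

Step 12
Reactants: 19 (1S,2S,3R,6R)-[1,2,3-tris(TBSO)-6-(4-methoxybenzyloxy)cyclohex-4-en-1-yl]methanol
Product: 20 (1R,2S,3R,6R)-1-(hydroxymethyl)-6-(4-methoxybenzyloxy)cyclohex-4-ene-1,2,3-triol
Conditions: Bu4NF, THF, rt → 45 °C
Reagents that add atoms: none
Why: Fluoride-driven desilylation clears the two secondary and the tertiary silyl ethers, and since no ester or leaving group is present the basic medium cannot cause acyl migration or elimination.

Step 13
Reactants: 20 (1R,2S,3R,6R)-1-(hydroxymethyl)-6-(4-methoxybenzyloxy)cyclohex-4-ene-1,2,3-triol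
Product: 21 (1R,2S,3R,6R)-3-benzoyloxy-1-(benzoyloxymethyl)-6-(4-methoxybenzyloxy)cyclohex-4-ene-1,2-diol
Conditions: BzCl (2.1 equiv), pyridine, CH2Cl2, −40 → −20 °C
Reagents that add atoms: benzoyl chloride O=C(Cl)c1ccccc1
Why: Kinetic regioselective benzoylation should take the primary C7 hydroxyl and the allylic C3 hydroxyl, because the C2 hydroxyl is screened by the quaternary C1 and the tertiary C1 hydroxyl is unreactive.

Step 14
Reactants: 21 (1R,2S,3R,6R)-3-benzoyloxy-1-(benzoyloxymethyl)-6-(4-methoxybenzyloxy)cyclohex-4-ene-1,2-diol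
Product: 22 (1S,2S,3R,6R)-2-acetoxy-3-benzoyloxy-1-(benzoyloxymethyl)-6-(4-methoxybenzyloxy)cyclohex-4-en-1-ol
Conditions: Ac2O, pyridine, DMAP (cat.), CH2Cl2, 0 °C
Reagents that add atoms: acetic anhydride CC(=O)OC(C)=O
Why: Standard acetylation esterifies the only remaining secondary hydroxyl, the tertiary C1 hydroxyl being too hindered to react under these mild conditions.

Step 15
Reactants: 22 (1S,2S,3R,6R)-2-acetoxy-3-benzoyloxy-1-(benzoyloxymethyl)-6-(4-methoxybenzyloxy)cyclohex-4-en-1-ol
Product: 23 (1S,2S,3R,6R)-2-acetoxy-3-benzoyloxy-1-(benzoyloxymethyl)cyclohex-4-ene-1,6-diol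
Conditions: DDQ, CH2Cl2/pH 7 buffer, 0 °C → rt
Reagents that add atoms: none
Why: Oxidative removal of the p-methoxybenzyl ether (hydride abstraction by DDQ and hydrolysis of the oxocarbenium ion) frees the C6 hydroxyl without touching the esters or the alkene.

Step 16
Reactants: 23 (1S,2S,3R,6R)-2-acetoxy-3-benzoyloxy-1-(benzoyloxymethyl)cyclohex-4-ene-1,6-diol
Product: 25 (1S,2S,3R,6S)-2-acetoxy-3-benzoyloxy-1-(benzoyloxymethyl)-7-oxabicyclo[4.1.0]hept-4-ene (EANPDB:ANNO_02019), via C6 mesylate 24 (not isolated)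
Conditions: MsCl, Et3N, CH2Cl2, −30 °C; then DBU, 0 °C → rt
Reagents that add atoms: none
Why: Sulfonylation selects the secondary allylic C6 hydroxyl over the tertiary one, and the C1 oxygen then displaces the trans mesylate by intramolecular SN2 (Williamson-type epoxide closure) with inversion at C6, which puts the oxirane on the face opposite C7 as the target requires.

Compound list
1 | 4-methoxybenzyl alcohol | COc1ccc(CO)cc1 | starting material
2 | chloromethyl methyl sulfide | CSCCl | starting material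
3 | 4-methoxybenzyl methylthiomethyl ether | COc1ccc(COCSC)cc1 | intermediate
4 | 4-methoxybenzyl chloromethyl ether | COc1ccc(COCCl)cc1 | intermediate (not isolated)
5 | (4-methoxybenzyloxymethyl)triphenylphosphonium chloride | COc1ccc(COC[P+](c2ccccc2)(c2ccccc2)c2ccccc2)cc1.[Cl-] | intermediate
6 | L-gulono-1,4-lactone | O=C1[C@@H](O)[C@@H](O)[C@@H]([C@@H](O)CO)O1 | starting material
7 | 5,6-O-isopropylidene-L-gulono-1,4-lactone | O=C1[C@@H](O)[C@@H](O)[C@@H]([C@@H]2COC(C)(C)O2)O1 | intermediate
8 | 2,3-bis-O-TBS-5,6-O-isopropylidene-L-gulono-1,4-lactone | O=C1[C@@H](O[Si](C)(C)C(C)(C)C)[C@@H](O[Si](C)(C)C(C)(C)C)[C@@H]([C@@H]2COC(C)(C)O2)O1 | intermediate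
9 | 2,3-bis-O-TBS-5,6-O-isopropylidene-L-gulonic acid N-methoxy-N-methylamide (4-OH free) | CON(C)C(=O)[C@@H](O[Si](C)(C)C(C)(C)C)[C@@H](O[Si](C)(C)C(C)(C)C)[C@H](O)[C@@H]1COC(C)(C)O1 | intermediate
10 | 2,3,4-tris-O-TBS-5,6-O-isopropylidene-L-gulonic acid N-methoxy-N-methylamide | CON(C)C(=O)[C@@H](O[Si](C)(C)C(C)(C)C)[C@@H](O[Si](C)(C)C(C)(C)C)[C@H](O[Si](C)(C)C(C)(C)C)[C@@H]1COC(C)(C)O1 | intermediate
11 | 2,3,4-tris-O-TBS-L-gulonic acid N-methoxy-N-methylamide (5,6-diol) | CON(C)C(=O)[C@@H](O[Si](C)(C)C(C)(C)C)[C@@H](O[Si](C)(C)C(C)(C)C)[C@H](O[Si](C)(C)C(C)(C)C)[C@@H](O)CO | intermediate (not isolated)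
12 | 2,3,4-tris-O-TBS-L-gulono-1,5-lactone (6-OH free) | O=C1[C@@H](O[Si](C)(C)C(C)(C)C)[C@@H](O[Si](C)(C)C(C)(C)C)[C@H](O[Si](C)(C)C(C)(C)C)[C@H](CO)O1 | intermediate
13 | 2,3,4-tris-O-TBS-L-gulono-1,5-lactone 6-aldehyde | O=C1[C@@H](O[Si](C)(C)C(C)(C)C)[C@@H](O[Si](C)(C)C(C)(C)C)[C@H](O[Si](C)(C)C(C)(C)C)[C@H](C=O)O1 | intermediate
14 | (4-methoxybenzyloxy)methylidenetriphenylphosphorane | COc1ccc(COC=P(c2ccccc2)(c2ccccc2)c2ccccc2)cc1 | intermediate (not isolated)
15 | (3S,4S,5R,6S)-3,4,5-tris(TBSO)-6-[(E)-2-(4-methoxybenzyloxy)ethenyl]oxan-2-one | O=C1[C@@H](O[Si](C)(C)C(C)(C)C)[C@@H](O[Si](C)(C)C(C)(C)C)[C@H](O[Si](C)(C)C(C)(C)C)[C@H](/C=C/OCc2ccc(OC)cc2)O1 | intermediate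
16 | trimethylsilyl ketene acetal of 15 (endocyclic C1=C7) | C[Si](C)(C)OC1=C(O[Si](C)(C)C(C)(C)C)[C@@H](O[Si](C)(C)C(C)(C)C)[C@H](O[Si](C)(C)C(C)(C)C)[C@H](/C=C/OCc2ccc(OC)cc2)O1 | intermediate (not isolated)
17 | trimethylsilyl ester of acid 18 | C[Si](C)(C)OC(=O)[C@@]1(O[Si](C)(C)C(C)(C)C)[C@@H](O[Si](C)(C)C(C)(C)C)[C@H](O[Si](C)(C)C(C)(C)C)C=C[C@H]1OCc2ccc(OC)cc2 | intermediate (not isolated)
18 | (1S,2S,3R,6R)-1,2,3-tris(TBSO)-6-(4-methoxybenzyloxy)cyclohex-4-ene-1-carboxylic acid | OC(=O)[C@@]1(O[Si](C)(C)C(C)(C)C)[C@@H](O[Si](C)(C)C(C)(C)C)[C@H](O[Si](C)(C)C(C)(C)C)C=C[C@H]1OCc2ccc(OC)cc2 | intermediate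
19 | (1S,2S,3R,6R)-[1,2,3-tris(TBSO)-6-(4-methoxybenzyloxy)cyclohex-4-en-1-yl]methanol | OC[C@@]1(O[Si](C)(C)C(C)(C)C)[C@@H](O[Si](C)(C)C(C)(C)C)[C@H](O[Si](C)(C)C(C)(C)C)C=C[C@H]1OCc2ccc(OC)cc2 | intermediate
20 | (1R,2S,3R,6R)-1-(hydroxymethyl)-6-(4-methoxybenzyloxy)cyclohex-4-ene-1,2,3-triol | OC[C@@]1(O)[C@@H](O)[C@H](O)C=C[C@H]1OCc2ccc(OC)cc2 | intermediate
21 | (1R,2S,3R,6R)-3-benzoyloxy-1-(benzoyloxymethyl)-6-(4-methoxybenzyloxy)cyclohex-4-ene-1,2-diol | O=C(c1ccccc1)OC[C@@]2(O)[C@@H](O)[C@H](OC(=O)c3ccccc3)C=C[C@H]2OCc4ccc(OC)cc4 | intermediate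
22 | (1S,2S,3R,6R)-2-acetoxy-3-benzoyloxy-1-(benzoyloxymethyl)-6-(4-methoxybenzyloxy)cyclohex-4-en-1-ol | O=C(c1ccccc1)OC[C@@]2(O)[C@@H](OC(C)=O)[C@H](OC(=O)c3ccccc3)C=C[C@H]2OCc4ccc(OC)cc4 | intermediate
23 | (1S,2S,3R,6R)-2-acetoxy-3-benzoyloxy-1-(benzoyloxymethyl)cyclohex-4-ene-1,6-diol | O=C(c1ccccc1)OC[C@@]2(O)[C@@H](OC(C)=O)[C@H](OC(=O)c3ccccc3)C=C[C@H]2O | intermediate
24 | (1R,2S,3R,6R)-2-acetoxy-3-benzoyloxy-1-(benzoyloxymethyl)-6-(methanesulfonyloxy)cyclohex-4-en-1-ol | O=C(c1ccccc1)OC[C@@]2(O)[C@@H](OC(C)=O)[C@H](OC(=O)c3ccccc3)C=C[C@H]2OS(C)(=O)=O | intermediate (not isolated)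
25 | (1S,2S,3R,6S)-2-acetoxy-3-benzoyloxy-1-(benzoyloxymethyl)-7-oxabicyclo[4.1.0]hept-4-ene | CC(=O)O[C@H]1[C@H](OC(=O)c2ccccc2)C=C[C@@H]2O[C@@]21COC(=O)c1ccccc1 | target

Total step count: 16 (steps 1 and 2 make the Wittig salt; steps 3 to 16 form the main line).
Longest linear sequence: 14 steps, from L-gulono-1,4-lactone 6 to target 25 (steps 3 to 16).

Steps most likely to fail

Step 10. The enolate may expel the C2 silyloxy group (E1cB) faster than it is silylated, or the trimethylsilyl ketene acetal may be lost by protodesilylation before the strained boat rearrangement occurs. The fallback sets out from lactone 15 and comes back at acid 18. It gives up metal-enolate generation for amine/silyl triflate soft enolisation: TBSOTf and Et3N in toluene should convert 15 into the tert-butyldimethylsilyl ketene acetal F1 without an anionic intermediate. This more robust acetal is heated in toluene to the rearranged tert-butyldimethylsilyl ester F2, which K2CO3 in aqueous methanol hydrolyses to 18.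

Step 13. Kinetic discrimination between the C3 and C2 hydroxyls may be insufficient, so that acylation goes too far or reaches C2. The fallback sets out from tetraol 20 and comes back at dibenzoate 21. It replaces kinetic selection by a temporary tether: t-Bu2Si(OTf)2 with 2,6-lutidine should bridge the cis-1,3-related O7 and O2 as the six-membered 2,7-O-di-tert-butylsilylene F3. BzCl, pyridine and DMAP can then acylate only O3, giving the silylene 3-benzoate F4. HF·pyridine removes the silylene to give the 3-benzoate triol F5, and one equivalent of BzCl at −40 °C benzoylates its primary hydroxyl to return to 21.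

Step 9. E/Z control may be poor, and the basic ylide may epimerise the α-acyloxy aldehyde or cause β-elimination. The fallback sets out from aldehyde 13 and comes back at lactone 15. It builds the E enol ether in two non-basic steps: Takai–Utimoto-type borylolefination (CrCl2, Cl2CHBpin, LiI, THF) should give the (E)-alkenyl pinacol boronate F6 stereoselectively. Cu(OAc)2-mediated oxidative C–O coupling (Chan–Lam type) with 4-methoxybenzyl alcohol 1 and Et3N in air then replaces boron by the ether oxygen with retention of the E geometry, giving 15.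

Further compounds
F1 | step 10 | tert-butyldimethylsilyl ketene acetal of lactone 15 | CC(C)(C)[Si](C)(C)OC1=C(O[Si](C)(C)C(C)(C)C)[C@@H](O[Si](C)(C)C(C)(C)C)[C@H](O[Si](C)(C)C(C)(C)C)[C@H](/C=C/OCc2ccc(OC)cc2)O1
F2 | step 10 | tert-butyldimethylsilyl ester of acid 18 | CC(C)(C)[Si](C)(C)OC(=O)[C@@]1(O[Si](C)(C)C(C)(C)C)[C@@H](O[Si](C)(C)C(C)(C)C)[C@H](O[Si](C)(C)C(C)(C)C)C=C[C@H]1OCc2ccc(OC)cc2
F3 | step 13 | 2,7-O-di-tert-butylsilylene derivative of tetraol 20 (O1 and O3 free) | CC(C)(C)[Si]1(C(C)(C)C)OC[C@@]2(O)[C@@H](O1)[C@H](O)C=C[C@H]2OCc3ccc(OC)cc3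
F4 | step 13 | 3-O-benzoyl-2,7-O-di-tert-butylsilylene derivative of tetraol 20 | CC(C)(C)[Si]1(C(C)(C)C)OC[C@@]2(O)[C@@H](O1)[C@H](OC(=O)c3ccccc3)C=C[C@H]2OCc4ccc(OC)cc4
F5 | step 13 | 3-O-benzoyl derivative of tetraol 20 (O1, O2 and O7 free) | OC[C@@]1(O)[C@@H](O)[C@H](OC(=O)c2ccccc2)C=C[C@H]1OCc3ccc(OC)cc3
F6 | step 9 | 2,3,4-tris-O-TBS L-gulo δ-lactone carrying an (E)-2-(pinacolboryl)vinyl group at C5 | O=C1[C@@H](O[Si](C)(C)C(C)(C)C)[C@@H](O[Si](C)(C)C(C)(C)C)[C@H](O[Si](C)(C)C(C)(C)C)[C@H](/C=C/B2OC(C)(C)C(C)(C)O2)O1
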